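The numbers in the tables are simulated for an exercise, noise included.

Amounts first: each percent of substrate held in open dimer is substrate that is not ring, and one open dimer holds two substrate, so you should ask how the dimer's final share moves with the charge.

| setting | Saturday's | Friday's | south | east | west |
|---|---|---|---|---|---|
| substrate | 0.70 M | 1.1 M | 0.50 M | 0.50 M | 0.50 M |
| activator | 0.50 M | 0.50 M | 0.500 M | 0.500 M | 0.500 M |
| temperature | 55 °C | 75 °C | 60 °C | 75 °C | 90 °C |
| remark | run made earlier | run made earlier |  |  |  |
| time |  |  | 15 h | 15 h | 15 h |

- Saturday's (time / h: ring / %, open dimer / %): 0.833: 1.4, 2.6; 2.50: 0.3, 5.0; 4.00: 0.6, 6.7; 6.00: 1.5, 11.0; 10.0: 3.0, 20.4; 12.0: 5.4, 23.7; 15.0: 5.5, 28.4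
- Friday's (time / h: ring / %, open dimer / %): 1.00: 3.1, 15.2; 2.00: 4.5, 29.8; 3.00: 6.0, 39.7; 4.00: 5.3, 45.6; 5.00: 5.3, 49.8; 6.00: 5.5, 49.4; 8.00: 4.5, 52.2

(standard deviation of a reading: 1 percentage point)

1. the flask with the highest share of ring in all that became ring or open dimer or over-reaction product or side product ("all alike" if they lie within 1.5 percentage points) (south / east / west / all alike)
2. share of ring in all that became ring or open dimer or over-reaction product or side product, south
3. share of ring in all that became ring or open dimer or over-reaction product or side product, east
4. share of ring in all that became ring or open dimer or over-reaction product or side product, west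

- percentages count the substrate that a species holds: one open dimer or side product counts as two

In Friday's run, dimer reaches 15.2% by 1.00 h, bends near 5.00 h and reads 52.2% at 8.00 h, which I take as its level. Now draw that level against the charge. Since a dimer needs two substrate to meet, I expect a thin charge to give a level rising in step with the charge. The runs show no charge above 1.1 M, so I draw the curve at 0.50 M of activator and only up to that charge. A simple curve that starts so and bends over is level = charge/(charge + K). Friday's level makes K = 1.01 M, and this half-level charge is the charge at which the curve puts half of the substrate in dimer.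

So the curve starts with slope 1/K, crosses the halfway mark at K, and flattens beyond it. Friday's charge lies above that knee, at 1.1 M. East has Friday's temperature and activator, but its 0.50 M is about half of K, so my reckoning puts east's dimer at 33.2%. That leaves 66.8% of the charge for ring and whatever the readings don't show, and Friday's ring reads 4.5% at 8.00 h.

The forecast names south, with 16%, 11% and 8% for south, east and west, holding that “heat should disfavour ring”.

The selectivity for ring comes out highest in east, at 40.5%, against 27.8% in south and 35.8% in west.

    substrate + activated form → open dimer (k = 0.0403 L mol⁻¹ min⁻¹, Ea = 89.0 kJ mol⁻¹)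
    substrate + activator → activated form (k = 0.0788 L mol⁻¹ min⁻¹, Ea = 90.0 kJ mol⁻¹)
    activator + ring → over-reaction product (k = 0.00386 L mol⁻¹ min⁻¹, Ea = 68.0 kJ mol⁻¹)
    substrate + ring → side product (k = 0.0492 L mol⁻¹ min⁻¹, Ea = 86.0 kJ mol⁻¹)
    activated form → ring (k = 0.0128 min⁻¹, Ea = 99.0 kJ mol⁻¹)
    (constants at 90 °C)

At 15.0 h, east holds 35.4% as open dimer, where K gave 33.2%, and its ring stands at 38.4%. Now carry K, read at 75 °C, to a flask like west with 0.12 M of substrate, far below the knee: the curve gives 10.6%, and that flask holds 9.04% as open dimer.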